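**Strategy.** The 18-membered ring is opened at the unsubstituted C7–C8 ethano bridge between rings A and D. The ring carbons that carry this bridge have only C–H neighbours, so no ortho oxygen can chelate ruthenium. Neither the C7' carbinol nor the congested ether at ring C is nearby. One ring-closing metathesis of an open-chain tetraaryl bis-styrene forms C7=C8 and the macrocycle together, and hydrogenation later erases the alkene. The precursor already contains both diaryl ethers and the (S)-C7' silyl ether. Its two vinyl groups are unveiled together from aryl bromides one step earlier. The ring A catechol is masked as a hydrogenolysable diphenylmethylene ketal.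

Key step: step 13

Remark: ring A is the trioxygenated ring, ring B the para-linked ring on C7', ring C the 1,2,3-trisubstituted ring on C8', ring D the meta-linked ring; C7' is (S) (OH > ring B carbon > C8' > H); the macrocyclic alkene is assumed and drawn as Z, but either geometry or a mixture serves equally because the double bond is hydrogenated.

**Step 1**
Reactants: 1 5-bromo-1,2,3-trimethoxybenzene
Product: 2 5-bromobenzene-1,2,3-triol
Conditions: BBr3 (3.5 equiv), CH2Cl2, −78 °C → rt; H2O
Reagents that add atoms: none
Why: Lewis-acid aryl methyl ether cleavage, in which BBr3 coordinates each methoxy oxygen, bromide removes the methyl group by SN2 attack and hydrolysis of the aryl borates frees the triol while the C–Br bond is inert.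

**Step 2**
Reactants: 2 5-bromobenzene-1,2,3-triol
Product: 3 6-bromo-2,2-diphenyl-1,3-benzodioxol-4-ol
Conditions: Ph2CCl2 (1.1 equiv), Ph2O, 170 °C, N2 stream
Reagents that add atoms: dichlorodiphenylmethane, ClC(Cl)(c1ccccc1)c1ccccc1
Why: Catechol ketalisation with a gem-dichloride, where only two neighbouring hydroxyls can span the Ph2C unit and the two neighbouring pairs of the symmetric triol are equivalent, so a single regioisomer with exactly one free phenol is expected, which a statistical twofold benzylation cannot offer.

**Step 3**
Reactants: 3 6-bromo-2,2-diphenyl-1,3-benzodioxol-4-ol; 4 4-fluorobenzaldehyde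
Product: 5 4-[(6-bromo-2,2-diphenyl-1,3-benzodioxol-4-yl)oxy]benzaldehyde (rings A and B)
Conditions: K2CO3, DMF, 110 °C
Reagents that add atoms: none
Why: Nucleophilic aromatic substitution by addition–elimination, in which the para formyl group stabilises the Meisenheimer adduct and fluoride departs, so the phenoxide of 3 attacks only the C–F carbon and the unactivated aryl bromide and the base-stable ketal persist.

**Step 4**
Reactants: 6 2-fluoro-3-hydroxybenzaldehyde
Product: 7 3-(benzyloxy)-2-fluorobenzaldehyde
Conditions: BnBr, K2CO3, DMF, rt
Reagents that add atoms: benzyl bromide, BrCc1ccccc1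
Why: Williamson ether synthesis, needed because a free ring C phenoxide would deactivate the neighbouring C–F bond towards the next substitution, and chosen because the benzyl group leaves in the same hydrogenation that saturates the bridge.

**Step 5**
Reactants: 7 3-(benzyloxy)-2-fluorobenzaldehyde; 8 3-bromophenol
Product: 9 3-(benzyloxy)-2-(3-bromophenoxy)benzaldehyde (rings C and D)
Conditions: K2CO3, DMA, 130 °C
Reagents that add atoms: none
Why: Nucleophilic aromatic substitution activated by the ortho formyl group, where attack comes perpendicular to the ring plane so the flanking benzyloxy group slows but should not block it, and the C–Br bond of the phenol partner has no activating group and stays.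

**Step 6**
Reactants: 9 3-(benzyloxy)-2-(3-bromophenoxy)benzaldehyde
Product: 10 [3-(benzyloxy)-2-(3-bromophenoxy)phenyl]methanol
Conditions: NaBH4, THF/MeOH, 0 °C
Reagents that add atoms: none
Why: Borohydride 1,2-reduction of an aromatic aldehyde, which touches neither the aryl bromide nor the ethers.

**Step 7**
Reactants: 10 [3-(benzyloxy)-2-(3-bromophenoxy)phenyl]methanol
Product: 11 1-(benzyloxy)-2-(3-bromophenoxy)-3-(chloromethyl)benzene
Conditions: SOCl2, DMF (cat.), CH2Cl2, 0 °C → rt
Reagents that add atoms: thionyl chloride, O=S(Cl)Cl
Why: Deoxychlorination through a chlorosulfite with Vilsmeier-type activation gives a primary benzylic chloride, the halide class that inserts zinc cleanly with little Wurtz coupling.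

**Step 8**
Reactants: 11 1-(benzyloxy)-2-(3-bromophenoxy)-3-(chloromethyl)benzene; 5 4-[(6-bromo-2,2-diphenyl-1,3-benzodioxol-4-yl)oxy]benzaldehyde
Product: 13 rac-2-[3-(benzyloxy)-2-(3-bromophenoxy)phenyl]-1-{4-[(6-bromo-2,2-diphenyl-1,3-benzodioxol-4-yl)oxy]phenyl}ethan-1-ol, via benzylzinc chloride 12 (not isolated)
Conditions: Zn dust, LiCl, THF, 25 °C; then 5, MgCl2, 25 °C; aq NH4Cl
Reagents that add atoms: zinc, [Zn] (atoms held only in intermediate 12)
Why: LiCl-promoted direct zinc insertion selects the benzylic C–Cl bond over aryl C–Br bonds, and the benzylic zinc chloride then adds 1,2 to the aromatic aldehyde (Barbier/Grignard-type carbonyl addition, accelerated by MgCl2), forming C7'–C8' with a racemic C7' that step 9 flattens.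

**Step 9**
Reactants: 13 racemic tetraaryl carbinol
Product: 14 2-[3-(benzyloxy)-2-(3-bromophenoxy)phenyl]-1-{4-[(6-bromo-2,2-diphenyl-1,3-benzodioxol-4-yl)oxy]phenyl}ethan-1-one
Conditions: Dess–Martin periodinane, CH2Cl2, 0 °C → rt
Reagents that add atoms: none
Why: Dess–Martin oxidation by ligand exchange at iodine and removal of the carbinol hydrogen converts the secondary benzylic alcohol into the aryl benzyl ketone under near-neutral conditions that spare ketal, benzyl ether and bromides.

**Step 10**
Reactants: 14 aryl benzyl ketone
Product: 15 (1S)-2-[3-(benzyloxy)-2-(3-bromophenoxy)phenyl]-1-{4-[(6-bromo-2,2-diphenyl-1,3-benzodioxol-4-yl)oxy]phenyl}ethan-1-ol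
Conditions: RuCl[(S,S)-TsDPEN](p-cymene) (2 mol %), HCO2H/Et3N (5:2), CH2Cl2, 35 °C
Reagents that add atoms: none
Why: Noyori–Ikariya asymmetric transfer hydrogenation, in whose outer-sphere six-membered transition state the conjugated ring B aryl lies beneath the η6-cymene (CH/π attraction) and the sp3 C8' methylene points away, so the (S,S)-catalyst should deliver hydride to the Re face and set (S)-C7' in the same sense as for acetophenone, irreversibly because CO2 escapes.

**Step 11**
Reactants: 15 (S)-carbinol
Product: 16 (S)-tert-butyldimethylsilyl ether of 15 (dibromide)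
Conditions: TBSCl, imidazole, DMAP (cat.), DMF, rt → 40 °C
Reagents that add atoms: tert-butyldimethylsilyl chloride, CC(C)(C)[Si](C)(C)Cl
Why: Imidazole-mediated O-silylation caps the activated benzylic alcohol without breaking the C7'–O bond, so the configuration is retained and the carbinol is later shielded from ruthenium hydrides and from the palladium surface.

**Step 12**
Reactants: 16 (S)-silyl ether dibromide; 17 vinylboronic acid pinacol ester (3 equiv)
Product: 18 open-chain (S)-silyl ether bis-styrene (16 with both bromines replaced by vinyl, one on ring A and one on ring D)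
Conditions: PdCl2(dppf) (5 mol %), K2CO3, 1,4-dioxane/H2O, 85 °C, BHT (trace)
Reagents that add atoms: none
Why: Twofold Suzuki–Miyaura vinylation (oxidative addition of zerovalent palladium into each C–Br bond, transmetalation from the boronate, reductive elimination) unveils both styrenes in one operation directly before use, so no polymerisable alkene has to survive an earlier step.

**Step 13**
Reactants: 18 open-chain (S)-silyl ether bis-styrene
Product: 19 macrocyclic stilbene (18-membered ring, C7=C8 drawn Z, (S)-C7' OTBS, ring A diphenylmethylene ketal, ring C benzyl ether)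
Conditions: second-generation Grubbs catalyst RuCl2(=CHPh)(PCy3)(H2IMes) (10 mol % in two portions), toluene, 1 mM, 80 °C, 18 added by syringe pump, Ar sparge; ethyl vinyl ether quench
Reagents that add atoms: none
Why: Ring-closing olefin metathesis by the Chauvin mechanism: the ruthenium benzylidene exchanges with one terminal styrene through a ruthenacyclobutane, the new aryl alkylidene captures the second styrene of the same molecule, and collapse of that metallacycle gives the C7=C8 stilbene and Ru=CH2, which re-enters the cycle while ethene is swept out. The closest known reaction type is the closure of bis-styrenes to macrocyclic stilbenes that are then saturated to bibenzyl cyclophanes. The one new ring is the 18-membered macrocycle, closed end to end as an endocyclic alkene between the vinyl-bearing carbons of rings A and D. No stereocentre is created, the neutral medium leaves the (S)-C7' silyl ether alone, and the alkene geometry is without consequence. The selectivity required is ring closure over chain growth, and it matters because internal stilbene links re-enter metathesis only sluggishly, so it is secured by pseudo-high dilution, ethene removal and the fold that the ortho-linked ring C and the meta-linked rings A and D give to the chain. Both reacting carbons sit between C–H positions, so there is neither steric hindrance nor an ortho alkoxy group that could hold ruthenium as a slow chelated benzylidene.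

**Step 14**
Reactants: 19 macrocyclic stilbene
Product: 20 (S)-C7' O-TBS ether of the target (saturated C7–C8 bridge, three free phenols)
Conditions: H2 (1 atm), 10% Pd/C, EtOAc/THF, rt
Reagents that add atoms: none
Why: Heterogeneous hydrogenation and hydrogenolysis, in which the stilbene adds H2 and the aryl benzyl ether and the doubly benzylic ketal C–O bonds cleave readily, whereas the bulky silyl ether keeps C7'–O off the metal and an aprotic solvent avoids the Pd/C-induced desilylation known in methanol, so (S)-C7' should stay intact.

**Step 15**
Reactants: 20 (S)-C7' O-TBS ether of the target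
Product: 21 target CNP0356934.1, (S)-configured at C7'
Conditions: TBAF, AcOH (1:1), THF, Ar, 0 °C → rt
Reagents that add atoms: none
Why: Fluoride-driven desilylation via pentacoordinate silicon breaks only the Si–O bond so C7' keeps its configuration, and the acetic acid buffer under argon keeps the catechol protonated and safe from base-promoted autoxidation while being far too weak to ionise the benzylic alcohol.

**Compound list**
1 | 5-bromo-1,2,3-trimethoxybenzene | COc1cc(Br)cc(OC)c1OC | starting material
2 | 5-bromobenzene-1,2,3-triol | Oc1cc(Br)cc(O)c1O | intermediate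
3 | 6-bromo-2,2-diphenyl-1,3-benzodioxol-4-ol | Oc1cc(Br)cc2OC(c3ccccc3)(c3ccccc3)Oc12 | intermediate
4 | 4-fluorobenzaldehyde | O=Cc1ccc(F)cc1 | starting material
5 | 4-[(6-bromo-2,2-diphenyl-1,3-benzodioxol-4-yl)oxy]benzaldehyde | O=Cc1ccc(cc1)Oc1cc(Br)cc2OC(c3ccccc3)(c3ccccc3)Oc12 | intermediate
6 | 2-fluoro-3-hydroxybenzaldehyde | O=Cc1cccc(O)c1F | starting material
7 | 3-(benzyloxy)-2-fluorobenzaldehyde | O=Cc1cccc(OCc2ccccc2)c1F | intermediate
8 | 3-bromophenol | Oc1cccc(Br)c1 | starting material
9 | 3-(benzyloxy)-2-(3-bromophenoxy)benzaldehyde | O=Cc1cccc(OCc2ccccc2)c1Oc1cccc(Br)c1 | intermediate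
10 | [3-(benzyloxy)-2-(3-bromophenoxy)phenyl]methanol | OCc1cccc(OCc2ccccc2)c1Oc1cccc(Br)c1 | intermediate
11 | 1-(benzyloxy)-2-(3-bromophenoxy)-3-(chloromethyl)benzene | ClCc1cccc(OCc2ccccc2)c1Oc1cccc(Br)c1 | intermediate
12 | [3-(benzyloxy)-2-(3-bromophenoxy)benzyl]zinc chloride (THF solution, not isolated) | Cl[Zn]Cc1cccc(OCc2ccccc2)c1Oc1cccc(Br)c1 | intermediate
13 | racemic tetraaryl carbinol | Brc1cc2OC(c3ccccc3)(c3ccccc3)Oc2c(c1)Oc1ccc(cc1)C(O)Cc1cccc(OCc2ccccc2)c1Oc1cccc(Br)c1 | intermediate
14 | aryl benzyl ketone | Brc1cc2OC(c3ccccc3)(c3ccccc3)Oc2c(c1)Oc1ccc(cc1)C(=O)Cc1cccc(OCc2ccccc2)c1Oc1cccc(Br)c1 | intermediate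
15 | (S)-carbinol | Brc1cc2OC(c3ccccc3)(c3ccccc3)Oc2c(c1)Oc1ccc(cc1)[C@@H](O)Cc1cccc(OCc2ccccc2)c1Oc1cccc(Br)c1 | intermediate
16 | (S)-silyl ether dibromide | Brc1cc2OC(c3ccccc3)(c3ccccc3)Oc2c(c1)Oc1ccc(cc1)[C@@H](O[Si](C)(C)C(C)(C)C)Cc1cccc(OCc2ccccc2)c1Oc1cccc(Br)c1 | intermediate
17 | vinylboronic acid pinacol ester | C=CB1OC(C)(C)C(C)(C)O1 | starting material
18 | open-chain (S)-silyl ether bis-styrene | C=Cc1cc2OC(c3ccccc3)(c3ccccc3)Oc2c(c1)Oc1ccc(cc1)[C@@H](O[Si](C)(C)C(C)(C)C)Cc1cccc(OCc2ccccc2)c1Oc1cccc(C=C)c1 | intermediate
19 | macrocyclic stilbene (drawn Z) | c1cc2cc(c1)/C=C\c1cc3OC(c4ccccc4)(c4ccccc4)Oc3c(c1)Oc1ccc(cc1)[C@@H](O[Si](C)(C)C(C)(C)C)Cc1cccc(OCc3ccccc3)c1O2 | intermediate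
20 | (S)-C7' O-TBS ether of the target | Oc1cc2cc(c1O)Oc1ccc(cc1)[C@@H](O[Si](C)(C)C(C)(C)C)Cc1cccc(O)c1Oc1cccc(c1)CC2 | intermediate
21 | CNP0356934.1 | Oc1cc2cc(c1O)Oc1ccc(cc1)[C@@H](O)Cc1cccc(O)c1Oc1cccc(c1)CC2 | target

**Total step count:** 15.
**Longest linear sequence:** 12 steps (steps 4–15, from 6). The ring A/B branch (steps 1–3) joins at step 8.

**Steps most likely to fail**

Step 13. Intermolecular metathesis may outpace ring closure, so that chains grow. There is little self-correction, because internal stilbene links re-enter the cycle slowly, and the catalyst may decay over the long addition. The fallback sets out from 18. Lemieux–Johnson cleavage of both vinyl groups (OsO4 cat., NaIO4, 2,6-lutidine, dioxane/H2O) should give the tetraaryl dialdehyde F1. An intramolecular McMurry coupling then joins the two formyl carbons reductively on low-valent titanium (TiCl4, Zn, pyridine, THF, reflux, syringe pump). This forms the same C7=C8 bond irreversibly. The fallback returns to the route at 19.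

Step 14. The silyl group may be lost early on the palladium surface, followed by hydrogenolysis of the C7'–O bond. Alternatively, slow ketal cleavage may force long contact times. The fallback sets out from 19 and separates the two reductions. Diimide (TsNHNH2, NaOAc, THF/H2O, reflux) cannot cleave C–O bonds and should saturate the alkene to the still fully protected saturated macrocycle F2. A short catalytic transfer hydrogenolysis (Pd(OH)2/C, 1,4-cyclohexadiene, EtOAc/EtOH, rt) then removes only the benzyl ether and the ketal. The fallback returns to the route at 20.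

Step 10. Facial selectivity may be poor, because the large C8' benzyl group carries an aryl ring of its own that could compete for the position beneath the arene ligand. Turnover of the electron-rich ketone may also be slow. The fallback sets out from racemic 13 and replaces asymmetric catalysis by resolution. Esterification with (S)-O-methylmandelic acid (EDC·HCl, DMAP, CH2Cl2) should give the (S)-carbinol ester F3 and the (R)-carbinol ester F4. These are separated by chromatography or crystallisation and assigned by the usual shielding model, and F4 is removed. Saponification of F3 (LiOH, THF/H2O) breaks only the acyl–oxygen bond. The fallback returns to the route at 15.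

**Further compounds**
F1 | step 13 | tetraaryl dialdehyde (18 with both vinyl groups replaced by formyl) | O=Cc1cc2OC(c3ccccc3)(c3ccccc3)Oc2c(c1)Oc1ccc(cc1)[C@@H](O[Si](C)(C)C(C)(C)C)Cc1cccc(OCc2ccccc2)c1Oc1cccc(C=O)c1
F2 | step 14 | saturated, fully protected macrocycle | c1cc2cc(c1)CCc1cc3OC(c4ccccc4)(c4ccccc4)Oc3c(c1)Oc1ccc(cc1)[C@@H](O[Si](C)(C)C(C)(C)C)Cc1cccc(OCc3ccccc3)c1O2
F3 | step 10 | (S)-O-methylmandelate of the (S)-carbinol | Brc1cc2OC(c3ccccc3)(c3ccccc3)Oc2c(c1)Oc1ccc(cc1)[C@@H](OC(=O)[C@@H](OC)c1ccccc1)Cc1cccc(OCc2ccccc2)c1Oc1cccc(Br)c1
F4 | step 10 | (S)-O-methylmandelate of the (R)-carbinol | Brc1cc2OC(c3ccccc3)(c3ccccc3)Oc2c(c1)Oc1ccc(cc1)[C@H](OC(=O)[C@@H](OC)c1ccccc1)Cc1cccc(OCc2ccccc2)c1Oc1cccc(Br)c1
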